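## The problem

1. The target is a 28-membered lactone-lactam. Ring atoms are numbered here from the propyl-bearing carbon C1 through the ester oxygen O2, the ester carbonyl C3, the enoate C4=C5, C6 (methyl), C7–C10, the ketone C11, C12–C14, C15 (ethyl), the diene C16=C17–C18=C19 (CH2OMe on C19), C20, C21, the carbinols C22 and C23, C24, the carbinol C25 and C26, to N27 and the lactam carbonyl C28.
2. No smaller ring and no rigid element holds the chain. Ring closure is therefore an end-to-end reaction of a 25-atom chain, and this closure, together with the stepwise making of the two acyl links on either side of C1, is the hardest part.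
3. The six stereocentres fall into groups that cannot control each other. C1 (S) stands alone between ester and amide. C6 (R) and C15 (R) are single alkyl branches, each next to an sp2 carbon and nine bonds apart. Only C22 (R), C23 (S) and C25 (S), an anti,anti-1,2,4-triol, are close enough for relay.
4. The C18=C19 double bond is trisubstituted, and C17 must stand cis to the methoxymethyl group and trans to C20.
5. The feature that opens the key step is the run O2–C1–C28–N27 with the acyl carbon C3 on O2. This is an α-acyloxy carboxamide, the exact product pattern of a Passerini reaction of a carboxylic acid (C3), butanal (C1 with its propyl group) and an isocyanide (N27, C28).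
6. A second feature is that C5–C10 and C11–C16 are two six-carbon runs, each with its alkyl branch on the second carbon. They are two opened 3-alkylcyclohexene rings laid head to tail.
7. Several groups need care:
   - the dienyl allylic methyl ether (acid);
   - the α-acyloxy amide next to a free C25 hydroxyl (base, acyl migration);
   - the C11 ketone (hydrides, organometallics, strong base);
   - the epimerisable aldehydes on the way to C6 and C15;
   - the isocyanide (acid, palladium, boranes).

## Retrosynthesis

**Cut 1: O2–C3 and C1–C28 (36 ⇒ 35 ⇒ 31 + 32).** The three hydroxyls are masked as silyl ethers (35). The unit C3(=O)–O2–C1(Pr)–C28(=O)–N27 is then taken apart in the Passerini sense into the acid C3, butanal 32 and the isocyanide N27≡C28. Acid and isocyanide are the two ends of one chain, 31. Each neighbouring single cut (O2–C3 alone or N27–C28 alone) leaves C1 and one acyl bond to be made beforehand from a chiral hydroxy acid. The double cut removes the ring, one stereocentre, the ester and the amide at once, and puts a C4 aldehyde in place of a chiral building block. Precursor 31 is an open chain with five stereocentres and two small end groups. The forward reaction must close end to end in preference to chain growth and must control the aldehyde face through a catalyst.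

**Cut 2: the chain ends (31 ⇒ 30 ⇒ 29).** The isocyanide comes from the formamide 29 by dehydration and the acid from the methyl ester. The order matters: an isocyanide withstands hydroxide, a formamide less so. An isocyanide would also poison every palladium or borane step, so it is made only after the last coupling. No skeletal bond is cut. The forward steps must leave the ketone, the diene and the silyl ethers alone.

**Cut 3: C19–C20 (29 ⇒ 18 + 27).** This sp2–sp3 bond divides the chain into the bromodiene 18 (C3–C19) and the vinyl triol piece 27 (C20–C26). A cut at C17–C18 would demand a stereodefined trisubstituted alkenyl halide on the triol piece. C20–C21 and C21–C22 are sp3–sp3 bonds without a handle. The chosen cut uses the vinyl group, which the making of the diol leaves behind anyway, as the nucleophile after hydroboration. The forward reaction must couple with retention at C19 in the presence of ketone, enoate and formamide.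

**Cut 4: C17–C18 (18 ⇒ 15 + 17; 17 ⇒ 16).** The atoms C18, C19 and CH2OMe are brought in as the dihalide 17, made in one step from 3-methoxypropyne 16. Its two halogens stand trans and differ in reactivity. The geometry of the trisubstituted alkene is thus written into a three-carbon piece and handed on by two couplings with retention. The forward reaction must insert into C–I only.

**Cut 5: C10–C11 (15 ⇒ 7 + 13).** The ketone is the natural seam. Cut on this side, C11 is an acyl donor (thioester 13) and C10 an alkylzinc made from iodide 7, which tolerates the enoate. The cut C11–C12 would need the opposite oxidation states at both fragment ends. Each half now carries one stereocentre.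

**Cut 6: reconnection of C5 with C10 and of C16 with C11 (7 ⇒ 5 ⇒ 3 ⇒ 1; 13 ⇒ 11 ⇒ 9 ⇒ 1).** Both halves are closed back to six-membered rings. A 3-alkylcyclohexenyl silyl enol ether (3 or 9) opens on ozonolysis to an aldehyde next to the branch and an acid at the far end, so the two ends are differentiated without protecting groups. Both enol ethers come from the same enone 1 by the same catalytic asymmetric conjugate addition, with methyl or ethyl as the nucleophile. Two remote stereocentres thus become two runs of one reaction on an achiral C6 ring.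

**Cut 7: C22–C23 (27 ⇒ 25 ⇒ 24 ⇒ 22 ⇒ 19).** C25 is bought with ethyl (S)-4-chloro-3-hydroxybutanoate 19, which also holds C23–C26 and the site for nitrogen. A reagent-controlled anti-hydroxyallylation of aldehyde 22 makes the C22–C23 bond, both carbinol centres and the vinyl group C20=C21 in one event. Cuts at C23–C24 or C24–C25 would set one centre at a time.

## Roads not taken

**Alternative 1:** the most obvious plan.
- *Cut:* the lactam bond N27–C28 (or the lactone bond O2–C3), with C1 bought as (S)-2-hydroxypentanoic acid A1.
- *Forward key step:* A1 is protected at its carboxyl group, acylated on oxygen with the C3 acid and released. The seco amino acid A2 is then closed by macrolactamisation at high dilution.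
- *Why the chosen plan is better:*
  - A1 is a fourth chiral building block with its own protection and release.
  - The two acyl links need two separate activations.
  - The activated carboxyl of A2 stands next to the acyloxy-bearing C1–H and can epimerise.
  - Amine and acid must be unmasked orthogonally beside three silyl ethers.
  - The longest line grows by several steps, and the ring closure sets no stereocentre.

**Alternative 2:**
- *Cut:* C17–C18 in the diene, far from the heteroatoms.
- *Forward key step:* ester and amide are made first. The open chain A3, with an (E)-alkenylboronate at C17 and a (Z)-alkenyl iodide at C18, is closed by an intramolecular Suzuki–Miyaura coupling.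
- *Why the chosen plan is better:*
  - The closure has good precedent and fixes the diene, but it needs the stereodefined trisubstituted iodide on the triol piece, which takes longer to reach than the vinyl group of 27.
  - It still needs A1 and both acylations.
  - Two labile termini must be carried through them.
  - C1 is untouched by the key step.

**Alternative 3:**
- *Cut:* O2–C3, made by ring expansion.
- *Forward key step:* the 25-membered lactam A4 (N27 acylated by C3) is N-acylated with a protected form of A1. Release of the hydroxyl gives imide A5, whose hydroxyl attacks C3 and widens the ring by three atoms.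
- *Why the chosen plan is better:*
  - The macrocyclisation is moved, not removed, since A4 must be closed at a hindered conjugated acid.
  - N-acylation of a secondary macrolactam asks for strong base or forcing conditions beside an enolisable ketone and an enoate.
  - A1 is still needed.

Key step: step 21

Assumption: the (R,R) antipode of the (salen)AlCl catalyst is taken as the one that guides the isocyanide to the Re face of butanal. Both antipodes are sold, and the sense is to be fixed beforehand on a simple acid, butanal and a simple primary isocyanide.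

## Steps

Step 1
Reactants: 1 cyclohex-2-en-1-one
Product: 3 (R)-trimethyl[(3-methylcyclohex-1-en-1-yl)oxy]silane, via zinc enolate 2 (not isolated)
Conditions: Me2Zn, Cu(OTf)2 (2 mol%), (R,S,S)-phosphoramidite from (R)-BINOL and bis[(S)-1-phenylethyl]amine (4 mol%), toluene, −25 °C; then Me3SiOTf, 0 °C
Reagents that add atoms: dimethylzinc C[Zn]C; trimethylsilyl trifluoromethanesulfonate C[Si](C)(C)OS(=O)(=O)C(F)(F)F
Why: Copper-catalysed asymmetric conjugate addition of a dialkylzinc to a cyclic enone; the chiral phosphoramidite on copper decides the face and sets the future C6 as R. O-Silylation of zinc enolate 2 freezes the double bond between the future C10 and C5 and so marks the bond to be cleaved.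

Step 2
Reactants: 3 (R)-trimethyl[(3-methylcyclohex-1-en-1-yl)oxy]silane
Product: 5 (5R,6E)-8-methoxy-5,7-dimethyl-8-oxooct-6-enoic acid, via aldehyde acid 4 (not isolated)
Conditions: O3, CH2Cl2/MeOH, −78 °C; Me2S, −78 °C to rt; concentrate; Ph3P=C(Me)CO2Me (2.2 equiv), CH2Cl2, rt; work-up at pH 4
Reagents that add atoms: ozone [O-][O+]=O; methyl 2-(triphenylphosphoranylidene)propanoate COC(=O)C(C)=P(c1ccccc1)(c1ccccc1)c1ccccc1
Why: Ozonolysis of a cyclic silyl enol ether gives an ω-oxo acid with unlike ends (the oxygen-bearing carbon becomes the acid C10, the CH carbon the aldehyde C5). The α-branched stabilised ylide gives the E-enoate in a base-free Wittig reaction, so the centre next to the aldehyde should not epimerise; the second equivalent of ylide covers the acid proton.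

Step 3
Reactants: 5 (5R,6E)-8-methoxy-5,7-dimethyl-8-oxooct-6-enoic acid
Product: 6 methyl (2E,4R)-8-hydroxy-2,4-dimethyloct-2-enoate
Conditions: BH3·SMe2, THF, 0 °C to rt; MeOH quench
Reagents that add atoms: none
Why: Chemoselective borane reduction: the free acid reacts through its acyloxyborane much faster than a conjugated ester or an electron-poor trisubstituted alkene.

Step 4
Reactants: 6 methyl (2E,4R)-8-hydroxy-2,4-dimethyloct-2-enoate
Product: 7 methyl (2E,4R)-8-iodo-2,4-dimethyloct-2-enoate
Conditions: I2, PPh3, imidazole, CH2Cl2, 0 °C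
Reagents that add atoms: iodine [I][I]
Why: Appel-type iodination of a primary alcohol under neutral conditions; no stereocentre takes part.

Step 5
Reactants: 1 cyclohex-2-en-1-one
Product: 9 (R)-[(3-ethylcyclohex-1-en-1-yl)oxy]trimethylsilane, via zinc enolate 8 (not isolated)
Conditions: Et2Zn, Cu(OTf)2 (2 mol%), (R,S,S)-phosphoramidite as in step 1 (4 mol%), toluene, −30 °C; then Me3SiOTf, 0 °C
Reagents that add atoms: diethylzinc CC[Zn]CC; trimethylsilyl trifluoromethanesulfonate C[Si](C)(C)OS(=O)(=O)C(F)(F)F
Why: The same copper-catalysed asymmetric conjugate addition with the same ligand antipode, so ethyl enters on the same face and the future C15 is R. The enol ether double bond lies between the future C11 and C16.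

Step 6
Reactants: 9 (R)-[(3-ethylcyclohex-1-en-1-yl)oxy]trimethylsilane
Product: 11 (R)-5-ethylhept-6-ynoic acid, via aldehyde acid 10 (not isolated)
Conditions: O3, CH2Cl2/MeOH, −78 °C; Me2S; concentrate; dimethyl (1-diazo-2-oxopropyl)phosphonate, K2CO3, MeOH, 0 °C to rt; work-up at pH 4
Reagents that add atoms: ozone [O-][O+]=O; dimethyl (1-diazo-2-oxopropyl)phosphonate CC(=O)C(=[N+]=[N-])P(=O)(OC)OC
Why: Ozonolysis as in step 2 gives the acid C11 and the aldehyde C16; the Ohira–Bestmann homologation turns the aldehyde into the terminal alkyne C16≡C17 while the acid rests as its carboxylate. α-Alkyl aldehydes as a rule pass these mild carbonate conditions with their configuration intact.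

Step 7
Reactants: 11 (R)-5-ethylhept-6-ynoic acid
Product: 12 S-ethyl (R)-5-ethylhept-6-ynethioate
Conditions: EtSH, DCC, DMAP (10 mol%), CH2Cl2, 0 °C to rt
Reagents that add atoms: ethanethiol CCS
Why: Steglich-type thioesterification. The thioester removes the acidic proton before the hydroboration and is the acyl donor of step 9.

Step 8
Reactants: 12 S-ethyl (R)-5-ethylhept-6-ynethioate
Product: 13 S-ethyl (5R,6E)-5-ethyl-7-(4,4,5,5-tetramethyl-1,3,2-dioxaborolan-2-yl)hept-6-enethioate
Conditions: pinacolborane, Cy2BH (10 mol%), neat, rt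
Reagents that add atoms: pinacolborane B1OC(C)(C)C(C)(C)O1
Why: Syn, anti-Markovnikov hydroboration of a terminal alkyne: Cy2BH adds and passes the alkenyl group on to pinacolborane, which gives the E-alkenylboronate. The branch at C15 reinforces the terminal placement of boron, and a thioester is inert to these boranes.

Step 9
Reactants: 7 methyl (2E,4R)-8-iodo-2,4-dimethyloct-2-enoate; 13 S-ethyl (5R,6E)-5-ethyl-7-(4,4,5,5-tetramethyl-1,3,2-dioxaborolan-2-yl)hept-6-enethioate
Product: 15 methyl (2E,4R,13R,14E)-13-ethyl-2,4-dimethyl-9-oxo-15-(4,4,5,5-tetramethyl-1,3,2-dioxaborolan-2-yl)pentadeca-2,14-dienoate, via alkylzinc iodide 14 (not isolated)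
Conditions: 7, Zn dust, LiCl, THF, 35 °C; then 13, PdCl2(PPh3)2 (5 mol%), toluene, rt
Reagents that add atoms: none
Why: Fukuyama coupling: zerovalent palladium inserts into the C–S bond, the alkylzinc iodide transfers C10 and the ketone C11 results without over-addition. Alkylzinc iodides tolerate esters, and an alkenylboronate does not transmetalate in the absence of base.

Step 10
Reactants: 16 3-methoxyprop-1-yne
Product: 17 (E)-2-bromo-1-iodo-3-methoxyprop-1-ene
Conditions: IBr, CH2Cl2, −78 to 0 °C, dark
Reagents that add atoms: iodine monobromide BrI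
Why: Electrophilic anti addition through an iodonium ion: iodine ends on the terminal carbon (C18), bromide opens at the internal carbon (C19) from the opposite side. Iodine therefore stands cis to CH2OMe and trans to bromine, which is the geometry needed for C17 and C20.

Step 11
Reactants: 15 methyl (2E,4R,13R,14E)-13-ethyl-2,4-dimethyl-9-oxo-15-(4,4,5,5-tetramethyl-1,3,2-dioxaborolan-2-yl)pentadeca-2,14-dienoate; 17 (E)-2-bromo-1-iodo-3-methoxyprop-1-ene
Product: 18 methyl (2E,4R,13R,14E,16E)-17-bromo-13-ethyl-18-methoxy-2,4-dimethyl-9-oxooctadeca-2,14,16-trienoate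
Conditions: PdCl2(dppf) (5 mol%), K3PO4 (aq), THF, rt; 17 in slight excess
Reagents that add atoms: none
Why: Suzuki–Miyaura coupling of two alkenyl partners with retention on both sides. The terminal C–I bond inserts palladium much faster than the internal C–Br bond, as in the known stepwise couplings of 1-iodo-2-haloalkenes, so the bromide is kept for step 18.

Step 12
Reactants: 19 ethyl (S)-4-chloro-3-hydroxybutanoate
Product: 20 ethyl (S)-4-azido-3-hydroxybutanoate
Conditions: NaN3, DMF, 90 °C
Reagents that add atoms: sodium azide [Na+].[N-]=[N+]=[N-]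
Why: SN2 displacement at the primary carbon C26; the carbinol centre C25 is not touched and stays S.

Step 13
Reactants: 20 ethyl (S)-4-azido-3-hydroxybutanoate
Product: 21 ethyl (S)-4-azido-3-(tert-butyldimethylsilyloxy)butanoate
Conditions: TBSCl, imidazole, DMF, rt
Reagents that add atoms: tert-butyldimethylsilyl chloride CC(C)(C)[Si](C)(C)Cl
Why: Standard silylation of a secondary alcohol. The azide is kept because a free amine would close on the ester to a γ-lactam.

Step 14
Reactants: 21 ethyl (S)-4-azido-3-(tert-butyldimethylsilyloxy)butanoate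
Product: 22 (S)-4-azido-3-(tert-butyldimethylsilyloxy)butanal
Conditions: i-Bu2AlH, CH2Cl2, −78 °C; Rochelle salt work-up
Reagents that add atoms: none
Why: Partial reduction of an ester through the tetrahedral aluminium acetal, which is stable in the cold; alkyl azides survive one equivalent of i-Bu2AlH at −78 °C.

Step 15
Reactants: 22 (S)-4-azido-3-(tert-butyldimethylsilyloxy)butanal
Product: 24 (3R,4S,6S)-7-azido-6-(tert-butyldimethylsilyloxy)hept-1-ene-3,4-diol, via α-boryl homoallyl borinate 23 (not isolated)
Conditions: (−)-α-pinene, BH3·SMe2, THF, 0 °C; allenylboronic acid pinacol ester, 0 °C; 22, Et2O, −78 °C; then NaOH, H2O2, 0 °C to rt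
Reagents that add atoms: allenylboronic acid pinacol ester C=C=CB1OC(C)(C)C(C)(C)O1; hydrogen peroxide OO
Why: Asymmetric allylboration with an (E)-γ-boryl allylborane: the chair transition state turns the E geometry into the anti relation C22/C23, and the isopinocampheyl groups from (−)-α-pinene choose the aldehyde face that gives 23S. Oxidation replaces boron at C22 by hydroxyl with retention (22R); the reagent overrides the weak bias of C25, so the C23/C25 relation is anti.

Step 16
Reactants: 24 (3R,4S,6S)-7-azido-6-(tert-butyldimethylsilyloxy)hept-1-ene-3,4-diol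
Product: 25 (3R,4S,6S)-7-azido-3,4,6-tris(tert-butyldimethylsilyloxy)hept-1-ene
Conditions: TBSOTf, 2,6-lutidine, CH2Cl2, 0 °C
Reagents that add atoms: tert-butyldimethylsilyl trifluoromethanesulfonate CC(C)(C)[Si](C)(C)OS(=O)(=O)C(F)(F)F
Why: The silyl triflate is reactive enough to silylate both hydroxyls of a hindered vicinal diol. One kind of protecting group on all three oxygens allows one final deprotection.

Step 17
Reactants: 25 (3R,4S,6S)-7-azido-3,4,6-tris(tert-butyldimethylsilyloxy)hept-1-ene
Product: 27 N-[(2S,4S,5R)-2,4,5-tris(tert-butyldimethylsilyloxy)hept-6-en-1-yl]formamide, via primary amine 26 (not isolated)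
Conditions: PPh3, THF/H2O, 50 °C; concentrate; HCO2Et, reflux
Reagents that add atoms: ethyl formate CCOC=O
Why: Staudinger reduction spares the terminal alkene; aminolysis of ethyl formate gives the N-alkylformamide, the storage form of the isocyanide.

Step 18
Reactants: 27 N-[(2S,4S,5R)-2,4,5-tris(tert-butyldimethylsilyloxy)hept-6-en-1-yl]formamide; 18 methyl (2E,4R,13R,14E,16E)-17-bromo-13-ethyl-18-methoxy-2,4-dimethyl-9-oxooctadeca-2,14,16-trienoate
Product: 29 methyl (2E,4R,13R,14E,16Z,20R,21S,23S)-20,21,23-tris(tert-butyldimethylsilyloxy)-13-ethyl-24-formamido-17-(methoxymethyl)-2,4-dimethyl-9-oxotetracosa-2,14,16-trienoate, via B-alkyl-9-BBN 28 (not isolated)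
Conditions: 27, 9-BBN (3 equiv), THF, rt; aq Cs2CO3; then 18, PdCl2(dppf) (10 mol%), AsPh3, DMF, rt to 45 °C
Reagents that add atoms: none
Why: B-alkyl Suzuki–Miyaura coupling: 9-BBN adds to the terminal carbon C20, aqueous base destroys the excess B–H before ketone 18 is added, and the alkenyl bromide couples with retention, so C20 ends trans to C17. Secondary amides are tolerated in this reaction type when extra borane covers the N–H.

Step 19
Reactants: 29 methyl (2E,4R,13R,14E,16Z,20R,21S,23S)-20,21,23-tris(tert-butyldimethylsilyloxy)-13-ethyl-24-formamido-17-(methoxymethyl)-2,4-dimethyl-9-oxotetracosa-2,14,16-trienoate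
Product: 30 methyl (2E,4R,13R,14E,16Z,20R,21S,23S)-20,21,23-tris(tert-butyldimethylsilyloxy)-13-ethyl-24-isocyano-17-(methoxymethyl)-2,4-dimethyl-9-oxotetracosa-2,14,16-trienoate
Conditions: POCl3, Et3N, CH2Cl2, −20 to 0 °C; aq Na2CO3 work-up
Reagents that add atoms: none
Why: Standard dehydration of an N-alkylformamide through its O-phosphorylated imidate. The basic medium spares the silyl ethers, the allylic ether and the ketone.

Step 20
Reactants: 30 methyl (2E,4R,13R,14E,16Z,20R,21S,23S)-20,21,23-tris(tert-butyldimethylsilyloxy)-13-ethyl-24-isocyano-17-(methoxymethyl)-2,4-dimethyl-9-oxotetracosa-2,14,16-trienoate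
Product: 31 (2E,4R,13R,14E,16Z,20R,21S,23S)-20,21,23-tris(tert-butyldimethylsilyloxy)-13-ethyl-24-isocyano-17-(methoxymethyl)-2,4-dimethyl-9-oxotetracosa-2,14,16-trienoic acid
Conditions: LiOH, THF/MeOH/H2O, rt to 35 °C; cold aq NaH2PO4, extraction; used at once
Reagents that add atoms: lithium hydroxide [Li+].[OH-]
Why: Saponification; isocyanides are stable to hydroxide, and no stereocentre stands next to an acidified position. The buffered work-up avoids the acid hydrolysis of the isocyanide, and without an aldehyde a carboxylic acid and an alkyl isocyanide coexist at room temperature.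

Step 21
Reactants: 31 (2E,4R,13R,14E,16Z,20R,21S,23S)-20,21,23-tris(tert-butyldimethylsilyloxy)-13-ethyl-24-isocyano-17-(methoxymethyl)-2,4-dimethyl-9-oxotetracosa-2,14,16-trienoic acid; 32 butanal
Product: 35 22,23,25-tris-O-(tert-butyldimethylsilyl) derivative of the target (1S,6R,15R,22R,23S,25S), via nitrilium carboxylate 33 (not isolated), via macrocyclic acyl imidate 34 (not isolated)
Conditions: (R,R)-[N,N'-bis(3,5-di-tert-butylsalicylidene)cyclohexane-1,2-diaminato]AlCl (20 mol%), 32 (20 equiv), 4 Å molecular sieves, toluene, −40 °C; 31 in toluene added by syringe pump over 24 h (final 1 mM); then −20 °C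
Reagents that add atoms: none
Why: Proposed new method: the closest known reaction types are the ring-closing Passerini reaction of ω-isocyano carboxylic acids with an added aldehyde, known without stereocontrol, and the intermolecular three-component Passerini reaction of aliphatic aldehydes under a chiral (salen)AlCl catalyst; the two have not been joined. The trivalent aluminium centre binds butanal 32, the isocyanide carbon of 31 (future C28) adds to the aldehyde carbon (future C1) and gives nitrilium 33; this C–C bond formation is a local, bimolecular event at the chain end, so the new stereocentre C1 is controlled by the salen ligand alone (Re-face attack gives S) and should follow the intermolecular precedent. The carboxylate at the far end then adds to the nitrilium carbon in a 27-endo-dig closure to acyl imidate 34. The oxygen on C1 attacks the C3 carbonyl through a five-membered cyclic transition state (5-exo-trig), and this irreversible O-to-O acyl shift widens the ring by one atom to the 28-membered lactone-lactam 35 while the imidate becomes the amide. Ring closure against chain growth is secured by the slow addition: aldehyde and catalyst stay in large excess, so the C–C bond forms at the rate of the usual concentrated reaction, whereas the stationary concentration of 31 and 33 is too low for one chain to meet another. The same low concentration of free acid starves the uncatalysed, acid-assisted background that would erode the selectivity at C1. Aldehyde is preferred to ketone because C11 is a dialkyl ketone, far less electrophilic than butanal, which is present in twentyfold excess. The silyl ether on the C25 oxygen keeps that oxygen from closing an oxazoline on the nitrilium carbon, and no other nucleophile is free in 31.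

Step 22
Reactants: 35 22,23,25-tris-O-(tert-butyldimethylsilyl) derivative of the target (1S,6R,15R,22R,23S,25S)
Product: 36 target CNP0489568.2
Conditions: HF·pyridine, pyridine, THF, 0 °C to rt
Reagents that add atoms: none
Why: Fluoride-driven cleavage of three secondary silyl ethers in a buffered, weakly acidic medium. This avoids the base-induced acyl migration of the α-acyloxy amide and the acid ionisation of the dienyl allylic ether.

## Compound list

1 | cyclohex-2-en-1-one | O=C1C=CCCC1 | starting material
2 | methylzinc (R)-3-methylcyclohex-1-en-1-olate | C[C@@H]1CCCC(O[Zn]C)=C1 | intermediate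
3 | (R)-trimethyl[(3-methylcyclohex-1-en-1-yl)oxy]silane | C[C@@H]1CCCC(O[Si](C)(C)C)=C1 | intermediate
4 | (R)-5-methyl-6-oxohexanoic acid | C[C@@H](C=O)CCCC(=O)O | intermediate
5 | (5R,6E)-8-methoxy-5,7-dimethyl-8-oxooct-6-enoic acid | COC(=O)/C(C)=C/[C@H](C)CCCC(=O)O | intermediate
6 | methyl (2E,4R)-8-hydroxy-2,4-dimethyloct-2-enoate | COC(=O)/C(C)=C/[C@H](C)CCCCO | intermediate
7 | methyl (2E,4R)-8-iodo-2,4-dimethyloct-2-enoate | COC(=O)/C(C)=C/[C@H](C)CCCCI | intermediate
8 | ethylzinc (R)-3-ethylcyclohex-1-en-1-olate | CC[C@@H]1CCCC(O[Zn]CC)=C1 | intermediate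
9 | (R)-[(3-ethylcyclohex-1-en-1-yl)oxy]trimethylsilane | CC[C@@H]1CCCC(O[Si](C)(C)C)=C1 | intermediate
10 | (R)-5-ethyl-6-oxohexanoic acid | CC[C@@H](C=O)CCCC(=O)O | intermediate
11 | (R)-5-ethylhept-6-ynoic acid | CC[C@@H](C#C)CCCC(=O)O | intermediate
12 | S-ethyl (R)-5-ethylhept-6-ynethioate | CC[C@@H](C#C)CCCC(=O)SCC | intermediate
13 | S-ethyl (5R,6E)-5-ethyl-7-(pinacolboryl)hept-6-enethioate | CC[C@@H](/C=C/B1OC(C)(C)C(C)(C)O1)CCCC(=O)SCC | intermediate
14 | [(5R,6E)-8-methoxy-5,7-dimethyl-8-oxooct-6-en-1-yl]zinc iodide | COC(=O)/C(C)=C/[C@H](C)CCCC[Zn]I | intermediate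
15 | methyl (2E,4R,13R,14E)-13-ethyl-2,4-dimethyl-9-oxo-15-(pinacolboryl)pentadeca-2,14-dienoate | COC(=O)/C(C)=C/[C@H](C)CCCCC(=O)CCC[C@@H](CC)/C=C/B1OC(C)(C)C(C)(C)O1 | intermediate
16 | 3-methoxyprop-1-yne | C#CCOC | starting material
17 | (E)-2-bromo-1-iodo-3-methoxyprop-1-ene | I/C=C(\COC)Br | intermediate
18 | methyl (2E,4R,13R,14E,16E)-17-bromo-13-ethyl-18-methoxy-2,4-dimethyl-9-oxooctadeca-2,14,16-trienoate | COC(=O)/C(C)=C/[C@H](C)CCCCC(=O)CCC[C@@H](CC)/C=C/C=C(\COC)Br | intermediate
19 | ethyl (S)-4-chloro-3-hydroxybutanoate | CCOC(=O)C[C@H](O)CCl | starting material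
20 | ethyl (S)-4-azido-3-hydroxybutanoate | CCOC(=O)C[C@H](O)CN=[N+]=[N-] | intermediate
21 | ethyl (S)-4-azido-3-(tert-butyldimethylsilyloxy)butanoate | CCOC(=O)C[C@H](O[Si](C)(C)C(C)(C)C)CN=[N+]=[N-] | intermediate
22 | (S)-4-azido-3-(tert-butyldimethylsilyloxy)butanal | O=CC[C@H](O[Si](C)(C)C(C)(C)C)CN=[N+]=[N-] | intermediate
23 | diisopinocampheylborinate of (3R,4S,6S)-7-azido-6-(tert-butyldimethylsilyloxy)-3-(pinacolboryl)hept-1-en-4-ol | C=C[C@@H](B1OC(C)(C)C(C)(C)O1)[C@@H](OB([C@H]1C[C@H]2C[C@@H]([C@@H]1C)C2(C)C)[C@H]1C[C@H]2C[C@@H]([C@@H]1C)C2(C)C)C[C@H](O[Si](C)(C)C(C)(C)C)CN=[N+]=[N-] | intermediate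
24 | (3R,4S,6S)-7-azido-6-(tert-butyldimethylsilyloxy)hept-1-ene-3,4-diol | C=C[C@@H](O)[C@@H](O)C[C@H](O[Si](C)(C)C(C)(C)C)CN=[N+]=[N-] | intermediate
25 | (3R,4S,6S)-7-azido-3,4,6-tris(tert-butyldimethylsilyloxy)hept-1-ene | C=C[C@@H](O[Si](C)(C)C(C)(C)C)[C@@H](O[Si](C)(C)C(C)(C)C)C[C@H](O[Si](C)(C)C(C)(C)C)CN=[N+]=[N-] | intermediate
26 | (2S,4S,5R)-2,4,5-tris(tert-butyldimethylsilyloxy)hept-6-en-1-amine | C=C[C@@H](O[Si](C)(C)C(C)(C)C)[C@@H](O[Si](C)(C)C(C)(C)C)C[C@H](O[Si](C)(C)C(C)(C)C)CN | intermediate
27 | N-[(2S,4S,5R)-2,4,5-tris(tert-butyldimethylsilyloxy)hept-6-en-1-yl]formamide | C=C[C@@H](O[Si](C)(C)C(C)(C)C)[C@@H](O[Si](C)(C)C(C)(C)C)C[C@H](O[Si](C)(C)C(C)(C)C)CNC=O | intermediate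
28 | N-[(2S,4S,5R)-7-(9-borabicyclo[3.3.1]nonan-9-yl)-2,4,5-tris(tert-butyldimethylsilyloxy)heptyl]formamide | C1CC2CCCC(C1)B2CC[C@@H](O[Si](C)(C)C(C)(C)C)[C@@H](O[Si](C)(C)C(C)(C)C)C[C@H](O[Si](C)(C)C(C)(C)C)CNC=O | intermediate
29 | seco formamide methyl ester (C3–C26 chain, name as in step 18) | COC(=O)/C(C)=C/[C@H](C)CCCCC(=O)CCC[C@@H](CC)/C=C/C=C(\COC)CC[C@@H](O[Si](C)(C)C(C)(C)C)[C@@H](O[Si](C)(C)C(C)(C)C)C[C@H](O[Si](C)(C)C(C)(C)C)CNC=O | intermediate
30 | seco isocyanide methyl ester (name as in step 19) | COC(=O)/C(C)=C/[C@H](C)CCCCC(=O)CCC[C@@H](CC)/C=C/C=C(\COC)CC[C@@H](O[Si](C)(C)C(C)(C)C)[C@@H](O[Si](C)(C)C(C)(C)C)C[C@H](O[Si](C)(C)C(C)(C)C)C[N+]#[C-] | intermediate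
31 | seco isocyano acid (name as in step 20) | OC(=O)/C(C)=C/[C@H](C)CCCCC(=O)CCC[C@@H](CC)/C=C/C=C(\COC)CC[C@@H](O[Si](C)(C)C(C)(C)C)[C@@H](O[Si](C)(C)C(C)(C)C)C[C@H](O[Si](C)(C)C(C)(C)C)C[N+]#[C-] | intermediate
32 | butanal | CCCC=O | starting material
33 | open-chain N-alkyl (S)-2-hydroxypentanenitrilium carboxylate (aluminium-bound in the flask) | [O-]C(=O)/C(C)=C/[C@H](C)CCCCC(=O)CCC[C@@H](CC)/C=C/C=C(\COC)CC[C@@H](O[Si](C)(C)C(C)(C)C)[C@@H](O[Si](C)(C)C(C)(C)C)C[C@H](O[Si](C)(C)C(C)(C)C)C[N+]#C[C@@H](O)CCC | intermediate
34 | 27-membered acyl imidate carrying the (S)-1-hydroxybutyl group on C28 | CCC[C@H](O)C(=N1)OC(=O)/C(C)=C/[C@H](C)CCCCC(=O)CCC[C@@H](CC)/C=C/C=C(\COC)CC[C@@H](O[Si](C)(C)C(C)(C)C)[C@@H](O[Si](C)(C)C(C)(C)C)C[C@H](O[Si](C)(C)C(C)(C)C)C1 | intermediate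
35 | 22,23,25-tris-O-(tert-butyldimethylsilyl) target | CCC[C@@H]1OC(=O)/C(C)=C/[C@H](C)CCCCC(=O)CCC[C@@H](CC)/C=C/C=C(\COC)CC[C@@H](O[Si](C)(C)C(C)(C)C)[C@@H](O[Si](C)(C)C(C)(C)C)C[C@H](O[Si](C)(C)C(C)(C)C)CNC1=O | intermediate
36 | CNP0489568.2 (1S,6R,15R,22R,23S,25S; 4E,16E,18Z) | CCC[C@@H]1OC(=O)/C(C)=C/[C@H](C)CCCCC(=O)CCC[C@@H](CC)/C=C/C=C(\COC)CC[C@@H](O)[C@@H](O)C[C@H](O)CNC1=O | target

## Step count and least certain steps

Total step count: 22.

Longest linear sequence: 11 steps. The three lines are of equal length:
- 19 to 36 through steps 12–22;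
- 1 to 36 through steps 5–9, 11 and 18–22;
- 1 to 36 through steps 1–4, 9, 11 and 18–22.

**Step 21 (key step).**
- *What may go wrong:* the nitrilium ion may be captured by a second chain (chain growth), or by traces of water or chloride, before the remote carboxylate arrives. The 27-membered closure has a low effective molarity. Face selectivity at C1 may also be eroded by the uncatalysed pathway.
- *Fallback (known chemistry):* C–C bond formation and ring closure are separated. Starting from 30, the same (salen)AlCl-catalysed Passerini reaction is run in its known intermolecular form at normal concentration with 32 and chloroacetic acid, and gives the α-chloroacetoxy amide F1. LiOH removes the chloroacetyl group and the methyl ester and gives the seco hydroxy acid F2. Shiina macrolactonisation (2-methyl-6-nitrobenzoic anhydride, DMAP, high dilution) closes O2–C3 and comes back to the route at 35.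

**Step 18.**
- *What may go wrong:* the borane may be consumed at the N–H or the carbonyl of the formamide. Oxidative addition and transmetalation at the hindered 2-bromodiene may be slow, which leaves time for protodeboronation and β-hydride loss.
- *Fallback:* nitrogen is carried in a borane-inert form, and the formamide is made after the coupling. Starting from 25, Staudinger reduction and trapping of 26 with Boc2O gives the carbamate F3. Hydroboration and coupling with 18 as in step 18 gives the coupled carbamate F4. Me3SiOTf and 2,6-lutidine, then methanol, release the primary amine F5. Ethyl formate converts it into 29, where the route is rejoined.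

**Step 11.**
- *What may go wrong:* after insertion of zerovalent palladium into the C–I bond, the neighbouring bromide may be lost by β-elimination. A second coupling at C–Br is also possible.
- *Fallback:* the ketone is made before the alkyne is functionalised, and the diene bond is formed without palladium. Starting from 12 and 7, Fukuyama coupling of 14 with 12 gives the alkynyl ketone F6. Hydrostannation (Bu3SnH, PdCl2(PPh3)2) gives the (E)-alkenylstannane F7. Coupling with 17 mediated by copper thiophene-2-carboxylate, Cu(O2CC4H3S), in NMP at rt joins C17 to C18 and comes back at 18.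

**Step 6.**
- *What may go wrong:* the α-ethyl aldehyde may epimerise by enolisation in carbonate/methanol before the homologation is complete.
- *Fallback:* the alkyne is left out. Starting from 9, ozonolysis as before is followed by a Takai–Utimoto olefination of 10 under non-basic conditions (Cl2CHBpin, CrCl2, LiI, THF). This gives the (E)-alkenylboronate acid F8. Thioesterification as in step 7 gives 13, where the route is rejoined.

## Further compounds

F1 | step 21 | methyl ester of the seco chain with N27 acylated by (S)-2-(chloroacetoxy)pentanoyl | COC(=O)/C(C)=C/[C@H](C)CCCCC(=O)CCC[C@@H](CC)/C=C/C=C(\COC)CC[C@@H](O[Si](C)(C)C(C)(C)C)[C@@H](O[Si](C)(C)C(C)(C)C)C[C@H](O[Si](C)(C)C(C)(C)C)CNC(=O)[C@H](CCC)OC(=O)CCl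
F2 | step 21 | seco hydroxy acid (free C3 acid, free C1 hydroxyl) | OC(=O)/C(C)=C/[C@H](C)CCCCC(=O)CCC[C@@H](CC)/C=C/C=C(\COC)CC[C@@H](O[Si](C)(C)C(C)(C)C)[C@@H](O[Si](C)(C)C(C)(C)C)C[C@H](O[Si](C)(C)C(C)(C)C)CNC(=O)[C@H](CCC)O
F3 | step 18 | tert-butyl N-[(2S,4S,5R)-2,4,5-tris(tert-butyldimethylsilyloxy)hept-6-en-1-yl]carbamate | C=C[C@@H](O[Si](C)(C)C(C)(C)C)[C@@H](O[Si](C)(C)C(C)(C)C)C[C@H](O[Si](C)(C)C(C)(C)C)CNC(=O)OC(C)(C)C
F4 | step 18 | seco methyl ester with NHBoc at C26 | COC(=O)/C(C)=C/[C@H](C)CCCCC(=O)CCC[C@@H](CC)/C=C/C=C(\COC)CC[C@@H](O[Si](C)(C)C(C)(C)C)[C@@H](O[Si](C)(C)C(C)(C)C)C[C@H](O[Si](C)(C)C(C)(C)C)CNC(=O)OC(C)(C)C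
F5 | step 18 | seco methyl ester with free NH2 at C26 | COC(=O)/C(C)=C/[C@H](C)CCCCC(=O)CCC[C@@H](CC)/C=C/C=C(\COC)CC[C@@H](O[Si](C)(C)C(C)(C)C)[C@@H](O[Si](C)(C)C(C)(C)C)C[C@H](O[Si](C)(C)C(C)(C)C)CN
F6 | step 11 | methyl (2E,4R,13R)-13-ethyl-2,4-dimethyl-9-oxopentadec-2-en-14-ynoate | COC(=O)/C(C)=C/[C@H](C)CCCCC(=O)CCC[C@@H](CC)C#C
F7 | step 11 | methyl (2E,4R,13R,14E)-13-ethyl-2,4-dimethyl-9-oxo-15-(tributylstannyl)pentadeca-2,14-dienoate | COC(=O)/C(C)=C/[C@H](C)CCCCC(=O)CCC[C@@H](CC)/C=C/[Sn](CCCC)(CCCC)CCCC
F8 | step 6 | (5R,6E)-5-ethyl-7-(pinacolboryl)hept-6-enoic acid | CC[C@@H](/C=C/B1OC(C)(C)C(C)(C)O1)CCCC(=O)O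
A1 | alternative 1 | (S)-2-hydroxypentanoic acid | CCC[C@H](O)C(=O)O
A2 | alternative 1 | seco amino acid (O2–C3 ester in place, free NH2 at C26, free C28 acid) | CCC[C@H](OC(=O)/C(C)=C/[C@H](C)CCCCC(=O)CCC[C@@H](CC)/C=C/C=C(\COC)CC[C@@H](O[Si](C)(C)C(C)(C)C)[C@@H](O[Si](C)(C)C(C)(C)C)C[C@H](O[Si](C)(C)C(C)(C)C)CN)C(=O)O
A3 | alternative 2 | open chain with (Z)-alkenyl iodide at C18 and (E)-alkenylboronate at C17 | I/C=C(\COC)CC[C@@H](O[Si](C)(C)C(C)(C)C)[C@@H](O[Si](C)(C)C(C)(C)C)C[C@H](O[Si](C)(C)C(C)(C)C)CNC(=O)[C@H](CCC)OC(=O)/C(C)=C/[C@H](C)CCCCC(=O)CCC[C@@H](CC)/C=C/B1OC(C)(C)C(C)(C)O1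
A4 | alternative 3 | 25-membered lactam (N27 bound to C3) | O=C1/C(C)=C/[C@H](C)CCCCC(=O)CCC[C@@H](CC)/C=C/C=C(\COC)CC[C@@H](O[Si](C)(C)C(C)(C)C)[C@@H](O[Si](C)(C)C(C)(C)C)C[C@H](O[Si](C)(C)C(C)(C)C)CN1
A5 | alternative 3 | N-[(S)-2-hydroxypentanoyl] imide of the 25-membered lactam | O=C1/C(C)=C/[C@H](C)CCCCC(=O)CCC[C@@H](CC)/C=C/C=C(\COC)CC[C@@H](O[Si](C)(C)C(C)(C)C)[C@@H](O[Si](C)(C)C(C)(C)C)C[C@H](O[Si](C)(C)C(C)(C)C)CN1C(=O)[C@@H](O)CCC
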